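**Plan**

1. Retrosynthetic cuts: (i) the upper/middle double linkage at C4(upper)–C8(middle) and C2(upper)–O–C7(middle), by annulation of a 2,4-bridged epiafzelechin bis-electrophile onto ring A of the middle unit; (ii) the middle/lower ketal bond C2(middle)–O7(lower), by acid ketalisation of a flav-2-ene; (iii) ring C of the middle unit at O1–C8a and C3–C4, giving a diaryl carbinol and an α-benzyloxy aryl ketone.
2. Enabling feature: in ring A of the middle unit O7 is para to C4a and C8a is ortho to it. A free 7-OH turns the benzylic C4 into a para-quinone methide carbon and a bromine on C8a makes C8a a second electrophilic site, so C4–C4a–C8a is a 1,3-dielectrophile matched by the O1–C2=C3 enol unit of the ketone.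
3. Forward order: lower afzelechin → 8-formyl derivative (its CHO carbon becomes C4 of the middle unit) → diaryl carbinol → ring C of the middle unit (key step) → 2,8-dioxabicyclo[3.3.1]nonane by ketalisation → upper unit annulated → global hydrogenolysis.
4. Stereochemistry: lower and upper units come from (+)-afzelechin and (−)-epiafzelechin; C4(middle) from a chiral phosphoric acid in the key step; C3(middle) by protonation anti to the C4 aryl group; C2(middle) by the bicyclic constraint; C4 and C2 of the upper unit by attack trans to its 3-O-benzyl group and by the bridge.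
5. Helpers: methoxymethyl on O7(lower) (blocks xanthene closure, leaves in the ketalisation), bromine on C8a (consumed), silyl ether on O7(middle), bromine on C8 of the upper donor and all benzyl groups (leave in the last step).

Key step: step 12

Remark (assumption): (+)-afzelechin (2R,3S) and (−)-epiafzelechin (2R,3R) are taken as purchasable natural products; flavan numbering is used and "upper", "middle", "lower" name the three flavan units of the target from its non-reducing end.

**Step 1**
Reactants: 1 5-bromobenzene-1,3-diol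
Product: 2 3-(benzyloxy)-5-bromophenol
Conditions: BnBr (1.0 equiv), K2CO3, acetone, reflux; mono-ether separated from diol and bis-ether
Reagents that add atoms: benzyl bromide, BrCc1ccccc1
Why: Williamson ether synthesis on a symmetric diol, so either hydroxyl gives the same mono-ether and recovered 1 can be recycled; no stereocentre is formed.

**Step 2**
Reactants: 2 3-(benzyloxy)-5-bromophenol
Product: 3 3-(benzyloxy)-4,5-dibromophenol
Conditions: NBS (1.0 equiv), MeCN, −30 to 0 °C
Reagents that add atoms: N-bromosuccinimide, O=C1CCC(=O)N1Br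
Why: electrophilic aromatic bromination in which the free hydroxyl, the strongest donor, should direct to its para position C4, which is also ortho to the benzyloxy group.

**Step 3**
Reactants: 3 3-(benzyloxy)-4,5-dibromophenol
Product: 4 [3-(benzyloxy)-4,5-dibromophenoxy](tert-butyl)dimethylsilane
Conditions: TBSCl, imidazole, DMF, rt
Reagents that add atoms: tert-butyldimethylsilyl chloride, CC(C)(C)[Si](C)(C)Cl
Why: imidazole-promoted silylation masks the acidic phenol for the magnesium step and can be removed later with fluoride.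

**Step 4**
Reactants: 5 2-(benzyloxy)-N-methoxy-N-methylacetamide; 6 [4-(benzyloxy)phenyl]magnesium bromide
Product: 7 2-(benzyloxy)-1-[4-(benzyloxy)phenyl]ethan-1-one
Conditions: THF, 0 °C; aqueous HCl work-up
Reagents that add atoms: none
Why: Weinreb ketone synthesis, in which the chelated tetrahedral adduct prevents over-addition.

**Step 5**
Reactants: 7 2-(benzyloxy)-1-[4-(benzyloxy)phenyl]ethan-1-one
Product: 8 (Z)-{[2-(benzyloxy)-1-(4-(benzyloxy)phenyl)ethenyl]oxy}trimethylsilane
Conditions: LiN(SiMe3)2, THF, −78 °C; Me3SiCl, −78 °C to rt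
Reagents that add atoms: chlorotrimethylsilane, C[Si](C)(C)Cl
Why: kinetic enolisation through a lithium chelate between the carbonyl and the α-benzyloxy oxygen should give the Z enolate, which is trapped on oxygen (silyl enol ether formation).

**Step 6**
Reactants: 9 (+)-afzelechin
Product: 10 5,7,4'-tri-O-benzylafzelechin
Conditions: BnBr (3.3 equiv), K2CO3, DMF, rt
Reagents that add atoms: benzyl bromide, BrCc1ccccc1
Why: Williamson etherification of the three phenols, the secondary 3-OH not being deprotonated by K2CO3; the two stereocentres are untouched.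

**Step 7**
Reactants: 10 5,7,4'-tri-O-benzylafzelechin
Product: 11 8-bromo-5,7,4'-tri-O-benzylafzelechin
Conditions: NBS, CH2Cl2, −78 to 0 °C
Reagents that add atoms: N-bromosuccinimide, O=C1CCC(=O)N1Br
Why: electrophilic bromination at C8, the most reactive position of the 5,7-dioxygenated ring A of benzylated flavan-3-ols.

**Step 8**
Reactants: 11 8-bromo-5,7,4'-tri-O-benzylafzelechin
Product: 13 5,7,4'-tri-O-benzyl-8-formylafzelechin, via aryllithium 12 (not isolated)
Conditions: n-BuLi (2.2 equiv), THF, −78 °C; DMF; aqueous NH4Cl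
Reagents that add atoms: N,N-dimethylformamide, CN(C)C=O
Why: deprotonation of the 3-OH followed by bromine–lithium exchange and formylation of the aryllithium with DMF (Bouveault-type aldehyde synthesis) fixes the future C4 of the middle unit on C8 of the lower unit.

**Step 9**
Reactants: 13 5,7,4'-tri-O-benzyl-8-formylafzelechin
Product: 14 5,4'-di-O-benzyl-8-formylafzelechin (free 7-OH and 3-OH)
Conditions: MgBr2·OEt2, toluene–Et2O, 80 °C; aqueous HCl work-up
Reagents that add atoms: none
Why: chelation-controlled debenzylation, in which magnesium held between the aldehyde oxygen and the ortho benzyloxy oxygen lets bromide remove only the 7-O-benzyl group (the 5-O-benzyl group is para to the aldehyde).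

**Step 10**
Reactants: 14 5,4'-di-O-benzyl-8-formylafzelechin
Product: 15 5,4'-di-O-benzyl-8-formyl-3,7-bis-O-(methoxymethyl)afzelechin
Conditions: NaH, MeOCH2Cl, THF–DMF, 0 °C to rt
Reagents that add atoms: chloromethyl methyl ether, COCCl
Why: Williamson-type alkylation of the phenoxide and the 3-alkoxide gives acid-labile acetals, so O7 stays masked through the copper step and is released in the ketalisation.

**Step 11**
Reactants: 4 [3-(benzyloxy)-4,5-dibromophenoxy](tert-butyl)dimethylsilane; 15 5,4'-di-O-benzyl-8-formyl-3,7-bis-O-(methoxymethyl)afzelechin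
Product: 18 [2-(benzyloxy)-6-bromo-4-hydroxyphenyl][5,4'-di-O-benzyl-3,7-bis-O-(methoxymethyl)afzelechin-8-yl]methanol (both carbinol epimers, used crude), via arylmagnesium chloride 16 (not isolated), via silyl carbinol 17 (not isolated)
Conditions: i-PrMgCl·LiCl, THF, −20 °C; then 15, −20 to 0 °C; then AcOH, Bu4NF, 0 °C
Reagents that add atoms: none
Why: bromine–magnesium exchange should occur at the bromine flanked by the benzyloxy group, the 2-bromoaryl Grignard reagent adds 1,2 to the aldehyde and buffered fluoride frees the para-hydroxyl; the carbinol centre forms without control and is erased in step 12.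

**Step 12**
Reactants: 18 diaryl carbinol (both epimers); 8 (Z)-{[2-(benzyloxy)-1-(4-(benzyloxy)phenyl)ethenyl]oxy}trimethylsilane
Product: 21 (4R)-3,5-bis(benzyloxy)-2-[4-(benzyloxy)phenyl]-4-[5,4'-di-O-benzyl-3,7-bis-O-(methoxymethyl)afzelechin-8-yl]-4H-chromen-7-ol (flav-2-ene), via para-quinone methide 19 (not isolated), via ketone 20 (not isolated)
Conditions: 3,3'-bis(2,4,6-triisopropylphenyl)-1,1'-binaphthyl-2,2'-diyl hydrogen phosphate [TRIP, 10 mol %], 4 Å MS, toluene, −20 °C to rt; then, same flask, CuI (20 mol %), 1,10-phenanthroline (40 mol %), Cs2CO3 (3 equiv), DMF, 100 °C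
Reagents that add atoms: none
Why: Proposed new method: the phosphoric acid dehydrates 18 to para-quinone methide 19 and holds it as a hydrogen-bonded ion pair, silyl enol ether 8 adds through C3 to the exocyclic C4 (1,6-addition of Mukaiyama–Michael type) with rearomatisation of ring A to ketone 20, and after the switch to base the caesium enolate of 20 is O-arylated at C8a under copper catalysis; the closest known reactions are acid-catalysed conjugate additions of π-nucleophiles to quinone methides made in situ from hydroxybenzhydrols and the copper-catalysed domino C-benzylation/intramolecular O-arylation of β-keto esters with 2-bromobenzyl bromides to 4H-chromenes, merged here in one flask on a simple aryl ketone. Ring C closes in the second event by a six-membered Ullmann-type C–O coupling of the enolate oxygen O1 onto C8a–Br, C-arylation being excluded because it would need a four-membered ring. C4 is the only new stereocentre that survives: it is set in the 1,6-addition by the chiral phosphate bound to the quinone methide oxygen (the acid is to be used as the enantiomer that delivers the 4R epimer, as the remote centres of the lower unit are not expected to bias the faces), while C3 ends as a planar enol ether carbon. The step needs addition of 8 to outrun Friedel–Crafts self-alkylation of the electron-rich rings (8 is the strongest π-nucleophile present) and needs O1–C8a coupling without diaryl ether formation; the methoxymethyl group on O7 of the lower unit keeps that oxygen from closing a xanthene onto C8a, and the only free phenoxide (O7 of ring A) is meta to the bromine and cannot reach it.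

**Step 13**
Reactants: 21 (4R)-flav-2-ene
Product: 22 3,5,4'-tri-O-benzylafzelechin-(2β→O→7,4β→8)-5,4'-di-O-benzylafzelechin (middle–lower dimer; free 7-OH on ring A of the middle unit, free 3-OH on the lower unit)
Conditions: HCl (1.25 M in MeOH), CH2Cl2, 0 to 40 °C
Reagents that add atoms: none
Why: acid removes both methoxymethyl acetals and protonates the enol ether at C3 anti to the pseudo-axial C4 aryl group (3-O-benzyl cis to the lower unit), and the C2 oxocarbenium ion is trapped by O7 of the lower unit on the only face it can reach, an acid-catalysed ketalisation that fixes C2 by the constraint of the 2,8-dioxabicyclo[3.3.1]nonane.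

**Step 14**
Reactants: 23 (−)-epiafzelechin
Product: 24 5,7,4'-tri-O-benzylepiafzelechin
Conditions: BnBr (3.3 equiv), K2CO3, DMF, rt
Reagents that add atoms: benzyl bromide, BrCc1ccccc1
Why: Williamson etherification of the phenols only; stereocentres untouched.

**Step 15**
Reactants: 24 5,7,4'-tri-O-benzylepiafzelechin
Product: 25 8-bromo-5,7,4'-tri-O-benzylepiafzelechin
Conditions: NBS, CH2Cl2, −78 °C
Reagents that add atoms: N-bromosuccinimide, O=C1CCC(=O)N1Br
Why: electrophilic bromination at C8 blocks the nucleophilic site of the donor against self-condensation; the bromine leaves in step 20.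

**Step 16**
Reactants: 25 8-bromo-5,7,4'-tri-O-benzylepiafzelechin
Product: 26 3,5,7,4'-tetra-O-benzyl-8-bromoepiafzelechin
Conditions: NaH, BnBr, Bu4NI (cat.), THF–DMF, 0 °C to rt
Reagents that add atoms: benzyl bromide, BrCc1ccccc1
Why: Williamson etherification of the secondary alcohol protects it during the two oxidations.

**Step 17**
Reactants: 26 3,5,7,4'-tetra-O-benzyl-8-bromoepiafzelechin
Product: 27 3,5,7,4'-tetra-O-benzyl-8-bromo-4β-(2-hydroxyethoxy)epiafzelechin
Conditions: DDQ, ethylene glycol, CH2Cl2, rt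
Reagents that add atoms: ethylene glycol, OCCO
Why: DDQ abstracts hydride from the benzylic C4 and the cation is trapped by the glycol trans to the 3-O-benzyl group (benzylic oxidative etherification), setting the 4β configuration.

**Step 18**
Reactants: 27 4β-(2-hydroxyethoxy) derivative
Product: 28 3,5,7,4'-tetra-O-benzyl-8-bromo-2β,4β-(ethane-1,2-diyldioxy)epiafzelechin (bridged ketal)
Conditions: DDQ, 4 Å MS, 1,2-dichloroethane, 60 °C
Reagents that add atoms: none
Why: a second DDQ hydride abstraction, now at the benzylic, oxygen-bearing C2, gives an oxocarbenium ion that the tethered hydroxyl can close only from the β face, so the aryl group keeps its position.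

**Step 19**
Reactants: 22 middle–lower dimer; 28 bridged ketal
Product: 30 protected trimer, via hydroxyethyl ketal 29 (not isolated)
Conditions: BF3·OEt2 (0.5 equiv), 4 Å MS, CH2Cl2, −40 to 0 °C
Reagents that add atoms: none
Why: Lewis acid-mediated annulation of a 2,4-dioxygenated flavan with a phenol, in which the C4 cation is attacked by C8 of ring A of the middle unit trans to the 3-O-benzyl group (Friedel–Crafts alkylation) and the C2 oxocarbenium ion is then closed by the adjacent 7-OH on the same face; C8 is preferred over C6 because it is flanked by the ring-tied O1 and not by a freely rotating benzyloxy group.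

**Step 20**
Reactants: 30 protected trimer
Product: 31 target
Conditions: H2 (1 atm), Pd(OH)2/C, Et3N, THF–MeOH, rt
Reagents that add atoms: none
Why: catalytic hydrogenolysis should cleave the nine benzyl ethers and the aryl bromide while the doubly linked ketals, which carry no hydrogenolysable benzylic C–O bond outside the bicycles, stay intact.

**Compound list**

1 | 5-bromobenzene-1,3-diol | Oc1cc(O)cc(Br)c1 | starting material
2 | 3-(benzyloxy)-5-bromophenol | Oc1cc(OCc2ccccc2)cc(Br)c1 | intermediate
3 | 3-(benzyloxy)-4,5-dibromophenol | Oc1cc(OCc2ccccc2)c(Br)c(Br)c1 | intermediate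
4 | [3-(benzyloxy)-4,5-dibromophenoxy](tert-butyl)dimethylsilane | CC(C)(C)[Si](C)(C)Oc1cc(OCc2ccccc2)c(Br)c(Br)c1 | intermediate
5 | 2-(benzyloxy)-N-methoxy-N-methylacetamide | CON(C)C(=O)COCc1ccccc1 | starting material
6 | [4-(benzyloxy)phenyl]magnesium bromide | Br[Mg]c1ccc(OCc2ccccc2)cc1 | starting material
7 | 2-(benzyloxy)-1-[4-(benzyloxy)phenyl]ethan-1-one | O=C(COCc1ccccc1)c1ccc(OCc2ccccc2)cc1 | intermediate
8 | (Z)-{[2-(benzyloxy)-1-(4-(benzyloxy)phenyl)ethenyl]oxy}trimethylsilane | C[Si](C)(C)O/C(c1ccc(OCc2ccccc2)cc1)=C\OCc1ccccc1 | intermediate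
9 | (+)-afzelechin, (2R,3S)-2-(4-hydroxyphenyl)chromane-3,5,7-triol | Oc1ccc([C@H]2Oc3cc(O)cc(O)c3C[C@@H]2O)cc1 | starting material
10 | 5,7,4'-tri-O-benzylafzelechin | c7ccccc7COc1ccc([C@H]2Oc3cc(OCc7ccccc7)cc(OCc7ccccc7)c3C[C@@H]2O)cc1 | intermediate
11 | 8-bromo-5,7,4'-tri-O-benzylafzelechin | c7ccccc7COc1ccc([C@H]2Oc3c(Br)c(OCc7ccccc7)cc(OCc7ccccc7)c3C[C@@H]2O)cc1 | intermediate
12 | 8-lithio-5,7,4'-tri-O-benzylafzelechin lithium 3-alkoxide | c7ccccc7COc1ccc([C@H]2Oc3c([Li])c(OCc7ccccc7)cc(OCc7ccccc7)c3C[C@@H]2O[Li])cc1 | intermediate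
13 | 5,7,4'-tri-O-benzyl-8-formylafzelechin | c7ccccc7COc1ccc([C@H]2Oc3c(C=O)c(OCc7ccccc7)cc(OCc7ccccc7)c3C[C@@H]2O)cc1 | intermediate
14 | 5,4'-di-O-benzyl-8-formylafzelechin | c7ccccc7COc1ccc([C@H]2Oc3c(C=O)c(O)cc(OCc7ccccc7)c3C[C@@H]2O)cc1 | intermediate
15 | 5,4'-di-O-benzyl-8-formyl-3,7-bis-O-(methoxymethyl)afzelechin | c7ccccc7COc1ccc([C@H]2Oc3c(C=O)c(OCOC)cc(OCc7ccccc7)c3C[C@@H]2OCOC)cc1 | intermediate
16 | [2-(benzyloxy)-6-bromo-4-(tert-butyldimethylsilyloxy)phenyl]magnesium chloride | CC(C)(C)[Si](C)(C)Oc1cc(OCc2ccccc2)c([Mg]Cl)c(Br)c1 | intermediate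
17 | [2-(benzyloxy)-6-bromo-4-(tert-butyldimethylsilyloxy)phenyl][5,4'-di-O-benzyl-3,7-bis-O-(methoxymethyl)afzelechin-8-yl]methanol, both carbinol epimers | c7ccccc7COc1ccc([C@H]2Oc3c(C(O)c4c(OCc7ccccc7)cc(O[Si](C)(C)C(C)(C)C)cc4Br)c(OCOC)cc(OCc7ccccc7)c3C[C@@H]2OCOC)cc1 | intermediate
18 | [2-(benzyloxy)-6-bromo-4-hydroxyphenyl][5,4'-di-O-benzyl-3,7-bis-O-(methoxymethyl)afzelechin-8-yl]methanol, both carbinol epimers | c7ccccc7COc1ccc([C@H]2Oc3c(C(O)c4c(OCc7ccccc7)cc(O)cc4Br)c(OCOC)cc(OCc7ccccc7)c3C[C@@H]2OCOC)cc1 | intermediate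
19 | para-quinone methide, 3-(benzyloxy)-5-bromo-4-{[5,4'-di-O-benzyl-3,7-bis-O-(methoxymethyl)afzelechin-8-yl]methylidene}cyclohexa-2,5-dien-1-one | c7ccccc7COc1ccc([C@H]2Oc3c(C=C4C(OCc7ccccc7)=CC(=O)C=C4Br)c(OCOC)cc(OCc7ccccc7)c3C[C@@H]2OCOC)cc1 | intermediate
20 | (3S)-2-(benzyloxy)-1-[4-(benzyloxy)phenyl]-3-[2-(benzyloxy)-6-bromo-4-hydroxyphenyl]-3-[5,4'-di-O-benzyl-3,7-bis-O-(methoxymethyl)afzelechin-8-yl]propan-1-one, both C2 epimers | c7ccccc7COc1ccc([C@H]2Oc3c([C@@H](c4c(OCc7ccccc7)cc(O)cc4Br)C(OCc7ccccc7)C(=O)c4ccc(OCc7ccccc7)cc4)c(OCOC)cc(OCc7ccccc7)c3C[C@@H]2OCOC)cc1 | intermediate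
21 | (4R)-3,5-bis(benzyloxy)-2-[4-(benzyloxy)phenyl]-4-[5,4'-di-O-benzyl-3,7-bis-O-(methoxymethyl)afzelechin-8-yl]-4H-chromen-7-ol | c7ccccc7COc1ccc([C@H]2Oc3c([C@H]4c5c(OCc7ccccc7)cc(O)cc5OC(c5ccc(OCc7ccccc7)cc5)=C4OCc7ccccc7)c(OCOC)cc(OCc7ccccc7)c3C[C@@H]2OCOC)cc1 | intermediate
22 | 3,5,4'-tri-O-benzylafzelechin-(2β→O→7,4β→8)-5,4'-di-O-benzylafzelechin | c7ccccc7COc1ccc([C@H]2Oc3c(c(OCc7ccccc7)cc4c3[C@H]3c5c(OCc7ccccc7)cc(O)cc5O[C@@](c5ccc(OCc7ccccc7)cc5)(O4)[C@H]3OCc7ccccc7)C[C@@H]2O)cc1 | intermediate
23 | (−)-epiafzelechin, (2R,3R)-2-(4-hydroxyphenyl)chromane-3,5,7-triol | C1c2c(O)cc(O)cc2O[C@H](c2ccc(O)cc2)[C@@H]1O | starting material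
24 | 5,7,4'-tri-O-benzylepiafzelechin | C1c2c(OCc7ccccc7)cc(OCc7ccccc7)cc2O[C@H](c2ccc(OCc7ccccc7)cc2)[C@@H]1O | intermediate
25 | 8-bromo-5,7,4'-tri-O-benzylepiafzelechin | C1c2c(OCc7ccccc7)cc(OCc7ccccc7)c(Br)c2O[C@H](c2ccc(OCc7ccccc7)cc2)[C@@H]1O | intermediate
26 | 3,5,7,4'-tetra-O-benzyl-8-bromoepiafzelechin | C1c2c(OCc7ccccc7)cc(OCc7ccccc7)c(Br)c2O[C@H](c2ccc(OCc7ccccc7)cc2)[C@@H]1OCc7ccccc7 | intermediate
27 | 3,5,7,4'-tetra-O-benzyl-8-bromo-4β-(2-hydroxyethoxy)epiafzelechin | OCCO[C@H]1c2c(OCc7ccccc7)cc(OCc7ccccc7)c(Br)c2O[C@H](c2ccc(OCc7ccccc7)cc2)[C@@H]1OCc7ccccc7 | intermediate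
28 | 3,5,7,4'-tetra-O-benzyl-8-bromo-2β,4β-(ethane-1,2-diyldioxy)epiafzelechin | C8CO[C@H]1c2c(OCc7ccccc7)cc(OCc7ccccc7)c(Br)c2O[C@@](c2ccc(OCc7ccccc7)cc2)(O8)[C@@H]1OCc7ccccc7 | intermediate
29 | 4β→8 linked adduct of 28 and 22 with the 2β-(2-hydroxyethoxy) ketal still in place and free 7-OH on the middle unit | c7ccccc7COc1ccc([C@H]2Oc3c(c(OCc7ccccc7)cc4c3[C@H]3c5c(OCc7ccccc7)cc(O)c(c5O[C@@](c5ccc(OCc7ccccc7)cc5)(O4)[C@H]3OCc7ccccc7)[C@H]3c4c(OCc7ccccc7)cc(OCc7ccccc7)c(Br)c4O[C@@](c4ccc(OCc7ccccc7)cc4)(OCCO)[C@@H]3OCc7ccccc7)C[C@@H]2O)cc1 | intermediate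
30 | protected trimer | c7ccccc7COc1ccc([C@H]2Oc3c(c(OCc7ccccc7)cc4c3[C@H]3c5c(OCc7ccccc7)cc6c(c5O[C@@](c5ccc(OCc7ccccc7)cc5)(O4)[C@H]3OCc7ccccc7)[C@H]3c4c(OCc7ccccc7)cc(OCc7ccccc7)c(Br)c4O[C@@](c4ccc(OCc7ccccc7)cc4)(O6)[C@@H]3OCc7ccccc7)C[C@@H]2O)cc1 | intermediate
31 | target | Oc1ccc([C@H]2Oc3c(c(O)cc4c3[C@H]3c5c(O)cc6c(c5O[C@@](c5ccc(O)cc5)(O4)[C@H]3O)[C@H]3c4c(O)cc(O)cc4O[C@@](c4ccc(O)cc4)(O6)[C@@H]3O)C[C@@H]2O)cc1 | target

**Step count and risks**

Total step count: 20. Longest linear sequence: 10 steps (steps 6–13, 19 and 20, from (+)-afzelechin).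

Steps most likely to fail:

1. Step 12. The two catalytic events may not be compatible in one flask: self-alkylation of the electron-rich rings by the quinone methide, weak facial control by the acid at a doubly ortho-substituted diarylmethylidene, or slow copper coupling at the hindered, electron-rich C8a–Br. Fallback with known chemistry, setting out from 18 and 8: a Sc(OTf)3-catalysed Mukaiyama-type 1,6-addition to the quinone methide formed in situ should give ketone 20 together with the (3R)-epimer of ketone 20 F1, which are isolated as a mixture. A separate copper-catalysed intramolecular enolate O-arylation (CuI, 1,10-phenanthroline, Cs2CO3, DMF, 100 °C) should then give 21 together with the (4S)-epimer of flav-2-ene 21 F2. The two are diastereomers because of the lower unit and are separated by chromatography; the route is rejoined at 21.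

2. Step 13. Protonation at C3 may occur with poor facial selectivity, or the enol ether may hydrolyse before O7 of the lower unit is unmasked. Fallback, setting out from 21: deliberate hydrolysis with aqueous HCl in THF should give the ring-opened hydroxy ketone 2-(benzyloxy)-1-[4-(benzyloxy)phenyl]-3-[2-(benzyloxy)-4,6-dihydroxyphenyl]-3-(5,4'-di-O-benzylafzelechin-8-yl)propan-1-one F3 (diaryl carbon as in 21, in equilibrium with its lactols). The classical acid-catalysed double cyclodehydration of such a ketone with its two flanking phenols (TsOH, toluene, water removal) should then close the 2,8-dioxabicyclo[3.3.1]nonane, with C3 equilibrating through the enol under thermodynamic control. The route is rejoined at 22.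

3. Step 11. The bromine–magnesium exchange may take place at the wrong bromine, or the 2-bromoaryl Grignard reagent may lose magnesium halide to an aryne before it adds to the hindered aldehyde. Fallback, setting out from 2: iodination para to the hydroxyl with N-iodosuccinimide should give 3-(benzyloxy)-5-bromo-4-iodophenol F4, and silylation (TBSCl, imidazole) gives [3-(benzyloxy)-5-bromo-4-iodophenoxy](tert-butyl)dimethylsilane F5. Chemoselective iodine–magnesium exchange with i-PrMgCl·LiCl at −78 °C, where neither the bromine nor aryne formation competes, gives 16, and the route is rejoined there.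

**Further compounds**

F1 | step 12 | (3R)-epimer of ketone 20 (both C2 epimers) | c7ccccc7COc1ccc([C@H]2Oc3c([C@H](c4c(OCc7ccccc7)cc(O)cc4Br)C(OCc7ccccc7)C(=O)c4ccc(OCc7ccccc7)cc4)c(OCOC)cc(OCc7ccccc7)c3C[C@@H]2OCOC)cc1
F2 | step 12 | (4S)-epimer of flav-2-ene 21 | c7ccccc7COc1ccc([C@H]2Oc3c([C@@H]4c5c(OCc7ccccc7)cc(O)cc5OC(c5ccc(OCc7ccccc7)cc5)=C4OCc7ccccc7)c(OCOC)cc(OCc7ccccc7)c3C[C@@H]2OCOC)cc1
F3 | step 13 | 2-(benzyloxy)-1-[4-(benzyloxy)phenyl]-3-[2-(benzyloxy)-4,6-dihydroxyphenyl]-3-(5,4'-di-O-benzylafzelechin-8-yl)propan-1-one (diaryl carbon as in 21, both C2 epimers) | c7ccccc7COc1ccc([C@H]2Oc3c([C@@H](c4c(OCc7ccccc7)cc(O)cc4O)C(OCc7ccccc7)C(=O)c4ccc(OCc7ccccc7)cc4)c(O)cc(OCc7ccccc7)c3C[C@@H]2O)cc1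
F4 | step 11 | 3-(benzyloxy)-5-bromo-4-iodophenol | Oc1cc(OCc2ccccc2)c(I)c(Br)c1
F5 | step 11 | [3-(benzyloxy)-5-bromo-4-iodophenoxy](tert-butyl)dimethylsilane | CC(C)(C)[Si](C)(C)Oc1cc(OCc2ccccc2)c(I)c(Br)c1
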